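The runs stem from a simulated flask with made-up constants, and the scatter is random.

At late times the target stood still at 73% of the starting material in the delta run and 73% in the alpha run, although 0.80 equiv of reagent had been charged in each.

| flask | starting material | second substrate | reagent | free catalyst | remark |
|---|---|---|---|---|---|
| gamma | 0.027 M | 0.50 equiv | 0.80 equiv | 3.4 mol% | run made earlier |
| delta | 0.027 M | 0.50 equiv | 0.80 equiv | 7.5 mol% | run made earlier |
| alpha | 0.041 M | 0.50 equiv | 0.80 equiv | 5 mol% | run made earlier |
| flask | 0.027 M | 0.500 equiv | 0.800 equiv | 5 mol% |  |

| run | time / h | target / % | starting material / % |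
|---|---|---|---|
| gamma | 3.00 | 25 | 81 |
| gamma | 8.00 | 46 | 50 |
| gamma | 15.0 | 68 | 31 |
| gamma | 25.0 | 72 | 26 |
| delta | 3.00 | 42 | 57 |
| delta | 8.00 | 69 | 29 |
| delta | 15.0 | 73 | 26 |
| delta | 25.0 | 73 | 25 |
| alpha | 2.00 | 33 | 65 |
| alpha | 4.00 | 53 | 45 |
| alpha | 10.0 | 74 | 29 |
| alpha | 25.0 | 73 | 26 |

(readings scatter by 1.5 percentage points)

- the numbers in the tables scatter with a standard deviation of 1.5 percentage points

* apparent order in reagent when 50% of the starting material are converted (percent change of the rate of making target for one percent more reagent charged)
* factor on the rate of making target when 50% of the starting material are converted if free catalyst is charged twice over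

1. I took the reagent as the limiting reagent and this plateau as the end of its useful part. So for the flask, at 50% conversion, I reckoned the reserve at 23.0% of the starting-material charge.

2. I reckoned that extra reagent charged in the flask goes straight into that reserve. I therefore defined the reagent lever as the charge divided by the reserve at the conversion looked at: 3.48 for the flask.

3. I turned the question round. The apparent order is the momentary order in reagent times the lever, and an order near zero needs a momentary order near zero, because the lever stands at 3.48.

4. I read the momentary order from the delta run. From the first interval to the second the rate fell to 0.386 of its value, the starting material to 0.563 and the reserve to 0.337. Taking the rate as proportional to the starting material, I got a rough 0.348 from these readings.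

5. My reckoning for the flask was an order of 1.21. For the catalyst, delta had 2.21 times gamma's loading and reached 42% at 3.00 h against gamma's 46% at 8.00 h, so I expected a factor near 2.

6. The forecast gave 0.08 and 2, holding that “Reagent is therefore near zero order at 50% conversion”, which differs from my order.

7. The flask gave an order of 1.1 and a factor of 1.92.

    starting material + free catalyst ⇌ catalyst intermediate A (K = 14.0 M⁻¹, k = 140 M⁻¹ h⁻¹)
    reagent + catalyst intermediate A → free catalyst + target (k = 2800 M⁻¹ h⁻¹)
    second substrate + free catalyst ⇌ catalyst intermediate B (K = 25.0 M⁻¹, k = 93.0 M⁻¹ h⁻¹)
    reagent + catalyst intermediate B → free catalyst + second product (k = 97.0 M⁻¹ h⁻¹)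
    2 second substrate → self-condensation product (k = 11.0 M⁻¹ h⁻¹)

Divided by the lever of 3.48, the flask's order of 1.1 leaves a momentary order of 0.322. The apparent order in second substrate at 50% conversion was −0.071, and the largest single effect on it was the return of catalyst intermediate B to second substrate and free catalyst. In the run with that return taken away, that order came out at −0.37.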